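Target plus substrate holds at the substrate charge in the flask (beta run), 100% at its last reading, so the substrate goes nowhere but to target, and the question is what stops it.

| setting | beta | eta | flask |
|---|---|---|---|
| substrate | 3 M | 3 M | 3.0 M |
| partner | 1.5 M | 1.5 M | 1.50 M |
| free catalyst | 3 mM | 4.5 mM | 3.0 mM |
| temperature | 25 °C | 31 °C | 25 °C |
| remark | the very flask that is asked about, followed so far | run made earlier |  |
| time |  |  | 5.0 d |

- beta (time / h: target / %, substrate / %): 5.00: 14.9, 84.0; 15.0: 29.1, 70.6; 25.0: 33.1, 67.0; 40.0: 32.0, 67.5; 60.0: 32.9, 67.2; 72.0: 32.4, 67.8
- eta (time / h: target / %, substrate / %): 0.667: 7.4, 95.4; 1.00: 7.5, 92.9; 2.00: 17.1, 83.5; 3.00: 23.3, 78.3; 5.00: 29.2, 72.2; 8.00: 34.0, 66.5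

(standard deviation of a reading: 1 percentage point)

- dusk: at 5.0 d add free catalyst, 100% of the amount charged, then wait 40 h
- autumn: at 5.0 d raise the temperature by 25 K, then wait 40 h
- midnight: change nothing and wait 40 h more
- dawn: at 5.0 d take out 90% of the by-product then present, then wait 40 h

- the volume of additions can be left aside
- the analysis behind the earlier runs scatters by 1 percentage point, standard deviation

* target, in percent of the substrate first charged, at 5.0 d
* which option adds most target ("none" when 2 percentage points or less is all one gets) (dusk / autumn / midnight / dawn / none)
* target present, in percent of the substrate first charged, after dusk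
* target present, in percent of the substrate first charged, after autumn

1. I take the main step alone: substrate and partner give target and by-product, one to one. The partner is then the limiting reagent, and the target could reach 50.0% of the substrate charge. The readings level off at 32.6%, so 65.2% of the partner charge is accounted for as target.

2. I add one process: a first-order loss of partner beside the catalysed use. The two then share the partner, and I call the partner split, a selectivity factor, the partner going to target over the partner lost, summed over the whole run, here 1.87. I assume that it scales with the catalyst charge. The first reading gives a decay constant of 0.122 h⁻¹, which is a partner half-life of 5.67 h. The time 5.0 d is 21.2 such half-lives, so I expect no measurable partner by then.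

3. The rest is a reverse step, which would draw the same curve. The eta run stands at 34.0% in its last reading, above the level of the flask, with more catalyst and more heat. That is a weak hint, given the scatter, that the level moves, and I commit to the partner loss. My reckoning is 32.6% now and after each option, with best "none".

The forecast gives 32.6%, 32.7% after dusk, 33.8% after autumn and best dawn, on the ground that “The partner is not exhausted”. We part on the best option.

The flask gives 32.7%, 32.7% after dusk, 32.7% after autumn and best none, with dawn adding 0 percentage points.

    partner + free catalyst ⇌ catalyst intermediate A (K = 12.0 L mol⁻¹, k = 52.9 L mol⁻¹ h⁻¹, Ea = 60.0 kJ mol⁻¹, ΔH = −19.0 kJ mol⁻¹)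
    catalyst intermediate A → by-product + catalyst intermediate B (k = 88.5 h⁻¹, Ea = 90.0 kJ mol⁻¹)
    substrate + catalyst intermediate B → catalyst intermediate C (k = 111 L mol⁻¹ h⁻¹, Ea = 58.0 kJ mol⁻¹)
    catalyst intermediate C → free catalyst + target (k = 2030 h⁻¹, Ea = 73.0 kJ mol⁻¹)
    partner → decomposed reagent (k = 0.0518 h⁻¹, Ea = 90.0 kJ mol⁻¹)
    (constants at 25 °C)

While partner was present, free catalyst took it up towards catalyst intermediate A, with 82% of that turnover done by 12.0 h, and decomposed reagent formed beside it. By 60.0 h partner stood at 0% and free catalyst at >99.9%, with by-product over decomposed reagent at 1.88, against the split of 1.87 read from the target level. The neighbour charged with 7.5 × 10⁻⁴ M of free catalyst has a quarter of the charge, so the scaled split gives 15.9%, and that flask holds 16.2%.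

(Readings and results come from a simulation for substances that don't exist, and the scatter is random.)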